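## Retrosynthetic overview

1. Core numbering follows isochromene: C1H2, O2, C3 (propenyl), C4, C4a, C5, C6 (ketone), C7 (carbinol), C8 (ester), C8a (ring-fusion CH). The C8 orsellinate is cut last, back to diol 19. The C3 propenyl group and the O2-C3=C4 enol ether go back to a lactone whose C6 ketone is masked as a silyl dienol ether (15).
2. Feature on which the plan rests: in the carbocycle, the C6 ketone, the C4a=C5 alkene and the C7 tertiary carbinol, with the C7 oxygen 1,4 to C4a, are the ring-opened form of a 7-oxabicyclo[2.2.1]heptene. Its oxygen spans C7 and C4a, and its alkene is a C5=C6 silyl enol ether.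
3. That adduct (11) is cut at C7-C8 and C4a-C8a to 3-silyloxy-2-methylfuran 10, whose (E)-enone hangs on the C3 ester. One cycloaddition closes the carbocycle and the delta-lactone form of the pyran ring, and the endo acetyl at C8 later becomes C8-O by a retentive Baeyer-Villiger step.
4. Furan 10 comes from ethyl lactate, allyl acetoacetate and methyl vinyl ketone by dianion acylation, furanone closure, cross-metathesis and O-silylation.
5. Ring order: furan first, then carbocycle and lactone together in step 6. The furan-derived oxa-bridge is cleaved in step 7, and the lactone becomes the dihydropyran in step 11.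

Key step: step 6

Remark 1: applying the alpha-C-H...O binding model for oxazaborolidinium-enone complexes to 10 points to the (R)-diphenylprolinol-derived catalyst for the (7R,8S,8aS) series. This is a prediction, and the antipodal catalyst is equally available.
Remark 2: orsellinic acid and (E)-1-bromoprop-1-ene are taken as commercial. Racemic ethyl lactate suffices because its stereocentre becomes an sp2 furan carbon in step 5.

## Route

Step 1
Reactants: 1 ethyl lactate (racemic)
Product: 2 ethyl 2-(tert-butyldimethylsilyloxy)propanoate (racemic)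
Conditions: TBSCl, imidazole, DMF, 0 °C to rt
Reagents that add atoms: tert-butyldimethylsilyl chloride, CC(C)(C)[Si](C)(C)Cl
Why: Imidazole-promoted silylation of a secondary alcohol keeps the hydroxyl from quenching the dianion of step 2.

Step 2
Reactants: 3 allyl acetoacetate; 2 ethyl 2-(tert-butyldimethylsilyloxy)propanoate
Product: 5 allyl 6-(tert-butyldimethylsilyloxy)-3,5-dioxoheptanoate (racemic), via sodium lithium dianion of allyl acetoacetate 4 (not isolated)
Conditions: 3, NaH, THF, 0 °C; n-BuLi, 0 °C; then 2, -78 to 0 °C; 1 M HCl quench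
Reagents that add atoms: none
Why: In this Claisen-type gamma-acylation of an acetoacetate dianion the terminal carbanion is the more nucleophilic site, and the released ethoxide deprotonates the new 1,3-diketone so that no second addition follows.

Step 3
Reactants: 5 allyl 6-(tert-butyldimethylsilyloxy)-3,5-dioxoheptanoate
Product: 7 allyl 2-(5-methyl-4-oxo-4,5-dihydrofuran-2-yl)acetate (racemic), via allyl 6-hydroxy-3,5-dioxoheptanoate 6 (not isolated)
Conditions: 2 M HCl, THF, rt
Reagents that add atoms: none
Why: Acid removes the silyl ether, and the freed alpha'-hydroxy-1,3-diketone undergoes the known cyclodehydration (five-membered hemiketal, then loss of water) to the 3(2H)-furanone, whose endocyclic vinylogous ester is the stable tautomer.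

Step 4
Reactants: 7 allyl 2-(5-methyl-4-oxo-4,5-dihydrofuran-2-yl)acetate; 8 methyl vinyl ketone
Product: 9 (E)-4-oxopent-2-enyl 2-(5-methyl-4-oxo-4,5-dihydrofuran-2-yl)acetate (racemic)
Conditions: 8 (3 equiv), second-generation Hoveyda-Grubbs catalyst, RuCl2(H2IMes)(=CH-C6H4-2-OiPr) (5 mol %), CH2Cl2, 40 °C
Reagents that add atoms: none
Why: Olefin cross-metathesis of a terminal allyl ester with an electron-poor vinyl ketone favours the cross product as the (E)-enone, and the trisubstituted electron-poor furanone alkene does not take part.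

Step 5
Reactants: 9 (E)-4-oxopent-2-enyl 2-(5-methyl-4-oxo-4,5-dihydrofuran-2-yl)acetate
Product: 10 (E)-4-oxopent-2-enyl 2-[5-methyl-4-(triisopropylsilyloxy)furan-2-yl]acetate
Conditions: TIPSOTf (1.05 equiv), Et3N, CH2Cl2, -78 to -20 °C; kept cold and used at once
Reagents that add atoms: triisopropylsilyl trifluoromethanesulfonate, CC(C)[Si](OS(=O)(=O)C(F)(F)F)(C(C)C)C(C)C
Why: In this soft enolisation the vinylogous-ester carbonyl of the furanone is the most Lewis-basic oxygen and is silylated first, and loss of the ring C-H next to it gives the aromatic 3-silyloxyfuran, so one equivalent of triflate at low temperature should spare the methyl enone.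

Step 6
Reactants: 10 (E)-4-oxopent-2-enyl 2-[5-methyl-4-(triisopropylsilyloxy)furan-2-yl]acetate
Product: 11 (4aS,7R,8S,8aR)-8-acetyl-7-methyl-6-(triisopropylsilyloxy)-1,7,8,8a-tetrahydro-4a,7-epoxyisochromen-3(4H)-one (oxygen bridge C4a-O-C7; C1 exo and syn to the bridge; acetyl endo)
Conditions: (R)-3,3-diphenyl-1-(2-methylphenyl)tetrahydro-1H,3H-pyrrolo[1,2-c][1,3,2]oxazaborole (C24H24BNO, 20 mol %), HN(SO2CF3)2 (18 mol %), CH2Cl2 (0.005 M), -78 to -40 °C; Et3N quench at -78 °C
Reagents that add atoms: none
Why: Proposed new method: the N-protonated oxazaborolidine binds the acetyl oxygen on the lone pair syn to C8 (alpha-C-H...O contact), lowers the enone LUMO and covers one enone face, and the furan diene (C7, C6, C5, C4a) then adds suprafacially in a normal-demand, concerted but asynchronous [4+2] in which C4a-C8a (to the enone beta-carbon) runs ahead of C7-C8; the closest known reaction types are the thermal intramolecular Diels-Alder reaction of furans and oxazaborolidinium-catalysed Diels-Alder reactions of enones with furan and with 2-(triisopropylsilyloxy)dienes, whose combination on an ester-tethered 3-silyloxyfuran has not been shown. The carbocycle (C4a, C5, C6, C7, C8, C8a) closes as the cyclohexene ring of a 7-oxabicyclo[2.2.1]heptene, and the six-membered lactone (C1, O2, C3, C4, C4a, C8a) closes in the fused mode through the four-atom tether, for which the ester must first turn into its lactone-like E rotamer, the main energetic toll of the step. C7 and C4a are set together because both new bonds form on one furan face and stay linked by the bridging oxygen, C8a is set by the short tether, which can only lie exo (C1 syn to the bridge), C8 is set by the (E)-alkene, which then puts the acetyl group endo and trans to C1, and the absolute sense of all four follows from the enone face that the catalyst leaves open. The regiochemistry needed runs against the polar bias of the 3-silyloxy group, which would pair C7 with the beta-carbon C8a, and it is the tether that secures it, since that pairing would demand an eight-membered bridged ring. Competing intermolecular Mukaiyama-Michael addition at C7 is held back by high dilution, and the bulky triisopropylsilyl group is chosen so that the enol ether outlives the strongly acidic catalyst. Since furan adducts can revert, the mixture is quenched cold and 11 is carried on without delay, so that the irreversible opening in step 7 drains any equilibrium.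

Step 7
Reactants: 11 oxa-bridged tricyclic lactone
Product: 12 (7R,8S,8aS)-8-acetyl-7-hydroxy-7-methyl-4,7,8,8a-tetrahydro-1H-isochromene-3,6-dione
Conditions: Bu4NF, AcOH (1:1), THF, -20 to 0 °C
Reagents that add atoms: none
Why: Removal of silicon by fluoride unmasks the C6 enolate, whose beta-leaving group is the bridge oxygen on C4a, so E1cB cleavage of the strained C4a-O bond (well known for enolates of 7-oxanorbornan-2-ones) gives the C6 ketone, the C4a=C5 alkene and the C7 alkoxide, which acetic acid protonates before the aldol unit can cleave or dehydrate, with C7, C8 and C8a untouched.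

Step 8
Reactants: 12 hydroxy enone methyl ketone
Product: 13 (7R,8S,8aS)-7-hydroxy-7-methyl-3,6-dioxo-3,4,6,7,8,8a-hexahydro-1H-isochromen-8-yl acetate
Conditions: CF3CO3H (preformed from urea-hydrogen peroxide and (CF3CO)2O), Na2HPO4, CH2Cl2, 0 °C
Reagents that add atoms: trifluoroperacetic acid (oxygen from urea-hydrogen peroxide), OOC(=O)C(F)(F)F
Why: In this Baeyer-Villiger oxidation the saturated methyl ketone takes up peracid faster than the hindered conjugated C6 ketone, secondary C8 migrates in preference to methyl and with retention of configuration, and the electron-poor C4a=C5 alkene resists epoxidation.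

Step 9
Reactants: 13 C8 acetate
Product: 14 (7R,8S,8aS)-7,8-dihydroxy-7-methyl-4,7,8,8a-tetrahydro-1H-isochromene-3,6-dione
Conditions: K2CO3 (1.5 equiv), MeOH, 0 °C; AcOH quench
Reagents that add atoms: none
Why: In this base-mediated transesterification (methanolysis of an acetate) the doubly activated C4 methylene is deprotonated first, so the lactone and the C6 ketone sit in one extended enolate that shields them from methoxide and blocks deprotonation at C8a while the acetate is cleaved.

Step 10
Reactants: 14 diol
Product: 15 (7R,8S,8aS)-7-methyl-6,7,8-tris(triethylsilyloxy)-1,7,8,8a-tetrahydro-3H-isochromen-3-one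
Conditions: TESOTf (3.3 equiv), Et3N, CH2Cl2, -78 to -20 °C
Reagents that add atoms: triethylsilyl trifluoromethanesulfonate, CC[Si](CC)(CC)OS(=O)(=O)C(F)(F)F
Why: The silyl triflate caps both hydroxyls and, by soft enolisation of the C6 ketone with loss of a C4 proton, gives the linearly conjugated silyl dienol ether, which masks C6 deliberately because any enolate-based activation of the lactone in 14 (phosphate or triflate) would land on the C6 oxygen, as it does on the ketone oxygen of beta-keto esters.

Step 11
Reactants: 15 tris(triethylsilyl) dienyl lactone; 16 (E)-1-bromoprop-1-ene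
Product: 19 (7R,8S,8aS)-7,8-dihydroxy-7-methyl-3-[(E)-prop-1-enyl]-1,7,8,8a-tetrahydro-6H-isochromen-6-one, via (E)-prop-1-enyllithium 17 (not isolated), via C3 lactol 18 (not isolated)
Conditions: 16, t-BuLi (2 equiv), Et2O, -78 °C; then 15 (1.1 equiv of 17), THF, -78 °C; AcOH; then HF-pyridine, THF, 0 °C
Reagents that add atoms: none
Why: Bromine-lithium exchange keeps the alkene geometry, the alkenyllithium adds 1,2 to the only carbonyl group left (lactone to lactol, as with sugar lactones), and Stork-Danheiser-type ionisation of the lactol gives an oxocarbenium ion that is discharged by loss of the C6 silyl group to the O2-C3=C4-C4a=C5-C6=O chromophore, while HF also frees the C7 and C8 hydroxyls.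

Step 12
Reactants: 20 orsellinic acid (2,4-dihydroxy-6-methylbenzoic acid)
Product: 21 tert-butyldimethylsilyl 2,4-bis(tert-butyldimethylsilyloxy)-6-methylbenzoate
Conditions: TBSCl (3.5 equiv), imidazole, DMF, rt
Reagents that add atoms: tert-butyldimethylsilyl chloride, CC(C)(C)[Si](C)(C)Cl
Why: Exhaustive imidazole-promoted silylation covers both phenols and the acid at room temperature, below the point at which orsellinic acid decarboxylates.

Step 13
Reactants: 21 tris-silylated orsellinic acid
Product: 22 2,4-bis(tert-butyldimethylsilyloxy)-6-methylbenzoyl chloride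
Conditions: (COCl)2, DMF (cat.), CH2Cl2, 0 °C to rt; used crude
Reagents that add atoms: oxalyl chloride, O=C(Cl)C(=O)Cl
Why: The known conversion of a silyl ester into the acid chloride by the Vilsmeier reagent from oxalyl chloride and DMF produces no HCl, so the phenolic silyl ethers are kept.

Step 14
Reactants: 19 diol; 22 protected orsellinoyl chloride
Product: 23 (7R,8S,8aS)-7-hydroxy-7-methyl-6-oxo-3-[(E)-prop-1-enyl]-1,7,8,8a-tetrahydro-6H-isochromen-8-yl 2,4-bis(tert-butyldimethylsilyloxy)-6-methylbenzoate
Conditions: 22 (1.5 equiv), Et3N, DMAP, CH2Cl2, 0 °C to rt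
Reagents that add atoms: none
Why: DMAP-catalysed acylation through the acylpyridinium salt picks the secondary C8 hydroxyl over the tertiary C7 hydroxyl on steric grounds, and at this stage C4 is sp2, so no enol competes for the acyl group and no stereocentre is touched.

Step 15
Reactants: 23 bis-silylated ester
Product: 24 target, (7R,8S,8aS)-7-hydroxy-7-methyl-6-oxo-3-[(E)-prop-1-enyl]-1,7,8,8a-tetrahydro-6H-isochromen-8-yl 2,4-dihydroxy-6-methylbenzoate
Conditions: Bu4NF, AcOH (1:1), THF, 0 °C
Reagents that add atoms: none
Why: Fluoride cleaves phenolic silyl ethers very readily, and the acetic acid buffer keeps the medium from becoming basic enough to remove H-8a and expel the C8 ester.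

## Compound list

1 | ethyl lactate (racemic) | CCOC(=O)C(C)O | starting material
2 | ethyl 2-(tert-butyldimethylsilyloxy)propanoate (racemic) | CCOC(=O)C(C)O[Si](C)(C)C(C)(C)C | intermediate
3 | allyl acetoacetate | C=CCOC(=O)CC(C)=O | starting material
4 | sodium lithium dianion of allyl acetoacetate | [Na+].[Li+].C=CCOC([O-])=CC(=C)[O-] | intermediate
5 | allyl 6-(tert-butyldimethylsilyloxy)-3,5-dioxoheptanoate (racemic) | C=CCOC(=O)CC(=O)CC(=O)C(C)O[Si](C)(C)C(C)(C)C | intermediate
6 | allyl 6-hydroxy-3,5-dioxoheptanoate (racemic) | C=CCOC(=O)CC(=O)CC(=O)C(C)O | intermediate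
7 | allyl 2-(5-methyl-4-oxo-4,5-dihydrofuran-2-yl)acetate (racemic) | C=CCOC(=O)CC1=CC(=O)C(C)O1 | intermediate
8 | methyl vinyl ketone | CC(=O)C=C | starting material
9 | (E)-4-oxopent-2-enyl 2-(5-methyl-4-oxo-4,5-dihydrofuran-2-yl)acetate (racemic) | CC(=O)/C=C/COC(=O)CC1=CC(=O)C(C)O1 | intermediate
10 | (E)-4-oxopent-2-enyl 2-[5-methyl-4-(triisopropylsilyloxy)furan-2-yl]acetate | Cc1oc(CC(=O)OC/C=C/C(C)=O)cc1O[Si](C(C)C)(C(C)C)C(C)C | intermediate
11 | (4aS,7R,8S,8aR)-8-acetyl-7-methyl-6-(triisopropylsilyloxy)-1,7,8,8a-tetrahydro-4a,7-epoxyisochromen-3(4H)-one | C[C@@]12O[C@]3(CC(=O)OC[C@H]3[C@@H]1C(C)=O)C=C2O[Si](C(C)C)(C(C)C)C(C)C | intermediate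
12 | (7R,8S,8aS)-8-acetyl-7-hydroxy-7-methyl-4,7,8,8a-tetrahydro-1H-isochromene-3,6-dione | O=C1CC2=CC(=O)[C@](C)(O)[C@@H](C(C)=O)[C@@H]2CO1 | intermediate
13 | (7R,8S,8aS)-7-hydroxy-7-methyl-3,6-dioxo-3,4,6,7,8,8a-hexahydro-1H-isochromen-8-yl acetate | O=C1CC2=CC(=O)[C@](C)(O)[C@@H](OC(C)=O)[C@@H]2CO1 | intermediate
14 | (7R,8S,8aS)-7,8-dihydroxy-7-methyl-4,7,8,8a-tetrahydro-1H-isochromene-3,6-dione | O=C1CC2=CC(=O)[C@](C)(O)[C@@H](O)[C@@H]2CO1 | intermediate
15 | (7R,8S,8aS)-7-methyl-6,7,8-tris(triethylsilyloxy)-1,7,8,8a-tetrahydro-3H-isochromen-3-one | O=C1C=C2C=C(O[Si](CC)(CC)CC)[C@](C)(O[Si](CC)(CC)CC)[C@@H](O[Si](CC)(CC)CC)[C@@H]2CO1 | intermediate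
16 | (E)-1-bromoprop-1-ene | C/C=C/Br | starting material
17 | (E)-prop-1-enyllithium | C/C=C/[Li] | intermediate
18 | C3 lactol, (7R,8S,8aS)-7-methyl-3-[(E)-prop-1-enyl]-6,7,8-tris(triethylsilyloxy)-1,7,8,8a-tetrahydro-3H-isochromen-3-ol (C3 epimers) | C/C=C/C1(O)C=C2C=C(O[Si](CC)(CC)CC)[C@](C)(O[Si](CC)(CC)CC)[C@@H](O[Si](CC)(CC)CC)[C@@H]2CO1 | intermediate
19 | (7R,8S,8aS)-7,8-dihydroxy-7-methyl-3-[(E)-prop-1-enyl]-1,7,8,8a-tetrahydro-6H-isochromen-6-one | C/C=C/C1=CC2=CC(=O)[C@](C)(O)[C@@H](O)[C@@H]2CO1 | intermediate
20 | orsellinic acid | Cc1cc(O)cc(O)c1C(=O)O | starting material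
21 | tert-butyldimethylsilyl 2,4-bis(tert-butyldimethylsilyloxy)-6-methylbenzoate | Cc1cc(O[Si](C)(C)C(C)(C)C)cc(O[Si](C)(C)C(C)(C)C)c1C(=O)O[Si](C)(C)C(C)(C)C | intermediate
22 | 2,4-bis(tert-butyldimethylsilyloxy)-6-methylbenzoyl chloride | Cc1cc(O[Si](C)(C)C(C)(C)C)cc(O[Si](C)(C)C(C)(C)C)c1C(=O)Cl | intermediate
23 | bis(tert-butyldimethylsilyl) ether of the target | C/C=C/C1=CC2=CC(=O)[C@](C)(O)[C@@H](OC(=O)c3c(C)cc(O[Si](C)(C)C(C)(C)C)cc3O[Si](C)(C)C(C)(C)C)[C@@H]2CO1 | intermediate
24 | CNP0130178.5, (7R,8S,8aS)-7-hydroxy-7-methyl-6-oxo-3-[(E)-prop-1-enyl]-1,7,8,8a-tetrahydro-6H-isochromen-8-yl 2,4-dihydroxy-6-methylbenzoate | C/C=C/C1=CC2=CC(=O)[C@](C)(O)[C@@H](OC(=O)c3c(C)cc(O)cc3O)[C@@H]2CO1 | target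

## Step count

Total step count: 15. Longest linear sequence: 13 (steps 1 to 11, 14 and 15).

## Steps most likely to fail

**Step 6.**
- What may go wrong: the ester tether may not reach its lactone-like rotamer at the low temperature the catalyst needs. The silyl enol ether may be protonated or drawn into conjugate addition. Facial selectivity may be poor.
- Fallback, from 10 to 13: the catalyst is dropped. An uncatalysed thermal intramolecular furan Diels-Alder reaction of 10 in dilute toluene (BHT, about 80 to 110 °C) should give the racemic adduct F1, with the same exo-tether, endo-acetyl relative configuration.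
- F1 is opened at once with Bu4NF and AcOH to the racemic hydroxy enone F2, which is oxidised as in step 8 to the racemic acetate F3.
- F3 is resolved by lipase-catalysed hydrolysis (Burkholderia cepacia lipase, pH 7 phosphate buffer, MTBE) run to about half conversion. By the empirical size rule for secondary alcohols, with quaternary C7 as the large group, the (8R)-acetate should be the one cleaved, giving the antipodal diol F4, which is separated.
- The untouched (7R,8S,8aS)-acetate is 13, where the route is rejoined.

**Step 7.**
- What may go wrong: water may be lost across C7-C8 with tautomerisation to a phenol, the C7-C8 bond may cleave by retro-aldol reaction, C8 may epimerise, or cycloreversion may occur before the bridge opens.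
- Fallback, from 11 to 12: the acidity of H-8 is removed before the bridge is opened. NaBH4 in MeOH and CH2Cl2 at -40 °C should reduce only the acetyl ketone to the carbinol adduct F5. The epimers at the new centre are of no consequence.
- Bu4NF and AcOH then open the bridge to the dihydroxy enone F6, in which neither the E1cB nor the retro-aldol path exists.
- Dess-Martin periodinane buffered with NaHCO3 restores the methyl ketone under neutral conditions and gives 12, which goes directly into step 8.

**Step 11.**
- What may go wrong: a second equivalent of the organolithium may add after ring-opening of the lactolate, deprotonation at C8a may replace addition, or the push-pull lactone may react sluggishly.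
- Fallback, from 14 to 19: C3 becomes the electrophile of a cross-coupling. Luche reduction of 14 (NaBH4, CeCl3·7H2O, MeOH, -78 °C) takes the C6 ketone out of conjugation with C4 and gives the triol lactone F7 (C6 epimers).
- TESOTf and 2,6-lutidine give the tris(triethylsilyl) ether F8.
- KHMDS and (PhO)2P(O)Cl in THF and HMPA at -78 °C now phosphorylate the only enolate oxygen available, giving the ketene acetal phosphate F9.
- Stille coupling with (E)-tributyl(prop-1-enyl)stannane (Pd(PPh3)4, a zerovalent palladium complex, LiCl, THF, reflux) gives the propenyl dienol ether F10.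
- Bu4NF and AcOH free the triol F11, and MnO2 in CH2Cl2 oxidises only the allylic C6 carbinol to give 19.

## Further compounds

F1 | step 6 | racemic oxa-bridged adduct (both enantiomers of 11) | C[C@@]12O[C@]3(CC(=O)OC[C@H]3[C@@H]1C(C)=O)C=C2O[Si](C(C)C)(C(C)C)C(C)C.C[C@]12O[C@@]3(CC(=O)OC[C@@H]3[C@H]1C(C)=O)C=C2O[Si](C(C)C)(C(C)C)C(C)C
F2 | step 6 | racemic hydroxy enone (both enantiomers of 12) | O=C1CC2=CC(=O)[C@](C)(O)[C@@H](C(C)=O)[C@@H]2CO1.O=C1CC2=CC(=O)[C@@](C)(O)[C@H](C(C)=O)[C@H]2CO1
F3 | step 6 | racemic acetate (both enantiomers of 13) | O=C1CC2=CC(=O)[C@](C)(O)[C@@H](OC(C)=O)[C@@H]2CO1.O=C1CC2=CC(=O)[C@@](C)(O)[C@H](OC(C)=O)[C@H]2CO1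
F4 | step 6 | (7S,8R,8aR)-7,8-dihydroxy-7-methyl-4,7,8,8a-tetrahydro-1H-isochromene-3,6-dione (antipode of 14) | O=C1CC2=CC(=O)[C@@](C)(O)[C@H](O)[C@H]2CO1
F5 | step 7 | 8-(1-hydroxyethyl) analogue of adduct 11 (carbinol epimers) | C[C@@]12O[C@]3(CC(=O)OC[C@H]3[C@@H]1C(C)O)C=C2O[Si](C(C)C)(C(C)C)C(C)C
F6 | step 7 | 8-(1-hydroxyethyl) analogue of hydroxy enone 12 (carbinol epimers) | O=C1CC2=CC(=O)[C@](C)(O)[C@@H](C(C)O)[C@@H]2CO1
F7 | step 11 | 6,7,8-trihydroxy-7-methyl-1,4,6,7,8,8a-hexahydro-3H-isochromen-3-one (C6 epimers) | O=C1CC2=CC(O)[C@](C)(O)[C@@H](O)[C@@H]2CO1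
F8 | step 11 | tris(triethylsilyl) ether of F7 | O=C1CC2=CC(O[Si](CC)(CC)CC)[C@](C)(O[Si](CC)(CC)CC)[C@@H](O[Si](CC)(CC)CC)[C@@H]2CO1
F9 | step 11 | C3 ketene acetal diphenyl phosphate of F8 | O=P(Oc1ccccc1)(Oc1ccccc1)OC1=CC2=CC(O[Si](CC)(CC)CC)[C@](C)(O[Si](CC)(CC)CC)[C@@H](O[Si](CC)(CC)CC)[C@@H]2CO1
F10 | step 11 | 3-[(E)-prop-1-enyl]-6,7,8-tris(triethylsilyloxy) dienol ether | C/C=C/C1=CC2=CC(O[Si](CC)(CC)CC)[C@](C)(O[Si](CC)(CC)CC)[C@@H](O[Si](CC)(CC)CC)[C@@H]2CO1
F11 | step 11 | 7-methyl-3-[(E)-prop-1-enyl]-6,7,8,8a-tetrahydro-1H-isochromene-6,7,8-triol (C6 epimers) | C/C=C/C1=CC2=CC(O)[C@](C)(O)[C@@H](O)[C@@H]2CO1
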